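Next to a neighbouring flask charged with a quarter of the starting material, the question for this flask is whether the charge moves the percentages at all.

starting material 0.015 M; gas 1.4 mM (held); time 1.5 h

    starting material + coupling partner ⇌ target (K1 = 2200 M⁻¹, k1 = 330 M⁻¹ s⁻¹)
    coupling partner ⇌ dormant form (K2 = 270, k2 = 0.0036 s⁻¹)
    target ⇌ isomer of the product B (K3 = 0.46, k3 = 8.8 × 10⁻⁴ s⁻¹)
    gas ⇌ coupling partner, rate k4*(csat - [coupling partner]) (k4 = 0.41 s⁻¹, csat = 1.4 mM)
    starting material + coupling partner ⇌ isomer of the product A (K5 = 6400 M⁻¹, k5 = 4.9 M⁻¹ s⁻¹)

1. which holds at 1.5 h: what has brought the reaction to rest, or that it has not come to rest (forward and back rates have come level / it is still moving / all of the starting material has reacted)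
2. amount of target at 1.5 h, in percent of the starting material charged
3. amount of isomer of the product A at 1.5 h, in percent of the starting material charged

- at the start none of coupling partner is dissolved
- the reaction counts as stopped when no species that holds the starting material changes by six tenths of a point or more over the second half of the time
- run time (flask): 1.5 h

The flask starts with no coupling partner dissolved. The gas feeds an empty solution at 0.574 mM s⁻¹, and that inflow falls as partner builds; by transfer alone, the gap to saturation has a half-life of 1.69 s, far shorter than the time. The reckoning made here takes the dissolved partner as held where inflow from the gas equals the forward leak into dormant form, and neglects the return. Setting k4 times (csat minus partner) equal to k2 times partner gives 1.39 mM.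

A partner concentration that stays put makes each step that uses it pseudo-first-order, and the forms of the starting material can then come level among themselves. At level, target stands to starting material as K1 times the held partner, 3.05, and isomer A stands to starting material as K5 times it, 8.88, while isomer B stands to target as 0.46. The held share of isomer A is 61.9%: isomer A over the sum of starting material, target and both isomers. The same sum puts target at 21.3%. The charge of starting material appears in neither.

Whether the flask gets there is a count of half-lives. Isomer A forms from starting material, which makes up 18.3% of what is not isomer A. The exchange therefore relaxes at k5 times partner times that fraction, plus the back constant k5/K5, a half-life of 0.0957 h. The time holds 15.7 of these. The exchange between target and isomer B, with a relaxation half-life of 0.0689 h, runs alongside at a like pace and lowers the true count somewhat. With the half-life still much shorter than the time, this reckoning commits to forward and back rates level, with the held shares as the yields.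

The forecast gives forward and back rates have come level, target 21.3% (20.5% to 22%) and isomer A 61.9% (60.5% to 63%), in its words: “simply share out according to their equilibrium ratios”.

The simulation of this flask gives forward and back rates have come level, with target 21.3% and isomer A 61.9%, against held shares of 21.3% and 61.9%; the partner reads 0.00139 M at 1.50 h. On the neighbouring flask the held share, free of the charge, stays 61.9%. That neighbour gives target 21.3% and isomer A 61.9%, with partner at 0.00139 M, and 7.0% of its charge remains as starting material.

The numbers are those of an exercise.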